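The earlier runs and the new flask stem from a simulated flask for substances that don't exist, noise included.

A small charge of partner has to serve the substrate twice: each double product takes two partners, each first product one.

| flask | substrate | partner | remark | time |
|---|---|---|---|---|
| teal | 0.065 M | 0.065 M | run made earlier |  |
| blue | 0.033 M | 0.065 M | run made earlier |  |
| noon | 0.065 M | 0.0650 M (fed, over 3.0 min) | all else is in the flask from the start; the feed brings no volume worth counting | 8.0 min |
| dusk | 0.065 M | 0.0650 M | everything together at the start | 8.0 min |
| dawn | 0.065 M (fed, over 3.0 min) | 0.0650 M | all else is in the flask from the start; the feed brings no volume worth counting | 8.0 min |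

teal run (percent of the substrate charged)

| time / min | double product / % | first product / % |
|---|---|---|
| 1.00 | 11.5 | 18.9 |
| 3.00 | 14.1 | 17.5 |
| 5.00 | 13.0 | 16.8 |
| 8.00 | 14.7 | 20.3 |

blue run (percent of the substrate charged)

| time / s | double product / % | first product / % |
|---|---|---|
| 12.0 | 1.4 | 13.6 |
| 25.0 | 8.9 | 19.1 |
| 40.0 | 12.8 | 18.6 |
| 50.0 | 15.6 | 18.8 |

(readings scatter by 1 percentage point)



- the flask that comes out highest in amount of double product, in percent of the substrate charged; "all alike" if 1.5 percentage points covers them all (noon / dusk / dawn / all alike)
- amount of double product at the end, in percent of the substrate charged, noon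
- amount of double product at the end, in percent of the substrate charged, dusk
- amount of double product at the end, in percent of the substrate charged, dawn

From 3.00 min on, the teal run stays near 13.9% double product (D) and 18.2% first product (M), both as shares of the substrate charged. With c_S and c_P the charges of substrate and partner, the sum (2D + M)c_S/c_P gives 46.1% for teal. This sum, the share of the partner charged that stands in the two read products, is the capture φ.

The bracket for noon follows from φ. From above, partner is the limiting reagent for double product: paired completely, it gives D = 50.0%. With M held at the teal plateau and the remaining partner paired, the bound tightens to 40.9%. From below, this reckoning takes the plateau itself, 13.9%, as read in teal: in noon a stall by balance, or a partner loss of first order, should leave φ near its teal value, and a loss of higher order in partner should raise it.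

Dawn is the mirror case, with substrate arriving into the whole partner charge, and this reckoning places it between zero and 13.9%. Dusk has the teal charges and belongs at the plateau. The reckoning commits to the order noon, dusk, dawn.

The forecast says all alike, with noon 14.3%, dusk 14% and dawn 14%: “If the stall is equilibrium, all flasks reach the same end point”. Its noon sits at the lower edge of the noon bracket, and its dawn at the upper edge of the dawn bracket.

The highest flask is noon, at 22.6%.

    substrate + partner → other mono adduct (k = 0.280 M⁻¹ s⁻¹)
    partner + other mono adduct → double product (k = 0.300 M⁻¹ s⁻¹)
    substrate + partner → first product (k = 0.330 M⁻¹ s⁻¹)
    2 partner → homo dimer (k = 0.360 M⁻¹ s⁻¹)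
    partner + first product → double product (k = 0.660 M⁻¹ s⁻¹)
    substrate → decomposition product (k = 5.70 × 10⁻⁶ s⁻¹)

Noon lies inside its bracket, dusk gives 13.4%, and dawn gives 5.14%, inside the dawn bracket. Homo dimer ends at 0.00446 M in noon, less than the 0.0115 M in dusk. With 19.1% first product, noon has φ = 64.2%, above the 46.1% read in the teal run. The neighbour of noon charged with 0.11 M of partner holds 46.0% double product and 15.0% first product, so its φ is 63.3%.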